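Reckon with the fraction of target kept, not the fraction made.

| flask | substrate | partner | temperature | remark | time |
|---|---|---|---|---|---|
| red | 8.5 mM | 2 equiv | 25 °C | run made earlier |  |
| blue | 35 mM | 2 equiv | 50 °C | run made earlier |  |
| ochre | 12 mM | 1.8 equiv | 25 °C | run made earlier |  |
| zeta | 12 mM | 2.00 equiv | 70 °C |  | 4.0 h |
| gamma | 12 mM | 1.30 equiv | 30 °C |  | 4.0 h |
| beta | 12 mM | 2.00 equiv | 55 °C |  | 4.0 h |
| alpha | 40 mM | 4.00 equiv | 70 °C |  | 4.0 h |

| run | time / h | target / % | substrate / % |
|---|---|---|---|
| red | 4.00 | 83.5 | 13.0 |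
| red | 8.00 | 90.0 | 5.9 |
| red | 12.0 | 88.5 | 3.8 |
| red | 15.0 | 87.6 | 6.0 |
| red | 20.0 | 84.8 | 4.7 |
| red | 25.0 | 82.2 | 5.0 |
| red | 30.0 | 81.5 | 3.7 |
| blue | 0.667 | 78.2 | 11.1 |
| blue | 0.833 | 76.2 | 11.3 |
| blue | 1.33 | 69.6 | 10.1 |
| blue | 2.50 | 58.0 | 10.1 |
| blue | 4.00 | 47.6 | 9.5 |
| blue | 5.00 | 41.4 | 9.1 |
| blue | 8.00 | 30.5 | 8.7 |
| ochre | 5.00 | 88.3 | 8.0 |
| ochre | 10.0 | 89.0 | 5.4 |
| ochre | 15.0 | 85.7 | 4.6 |
| ochre | 25.0 | 80.5 | 5.1 |
| ochre | 30.0 | 79.6 | 3.6 |

(standard deviation of a reading: 0.5 percentage points)

1. the flasks put in order of amount of target, in percent of the substrate charged, best first, at 4.0 h (zeta / gamma / beta / alpha)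
2. the same order at 12 min (zeta / gamma / beta / alpha)
3. the amount of target, in percent of the substrate charged of the flask you put first, at 4.0 h
4. the amount of target, in percent of the substrate charged of the flask you put last, at 4.0 h

**What does the blue run show once substrate falls slowly?** Target goes on falling. In the blue run, between 1.33 h and 8.00 h, substrate moves from 10.1% to 8.7%, while target sinks from 69.6% to 30.5%, a logarithmic rate of 0.124 h⁻¹.

**Is that rate a constant of target by itself?** No. In blue it runs at 0.176 h⁻¹ early and 0.102 h⁻¹ late, so I take the loss to be a step of target with free partner. Its rate is k·c·[target], where k is the loss constant and c the free partner. The kept fraction over a time t, with c held constant, is then φ = exp(−k·c·t).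

**How do you get c without a reading of partner?** By balance. I assume each substrate gone took one partner and each target lost took another. With S the charged substrate, e the equivalents, and a and p the fractions of substrate and target, c = S·(e − 2(1 − a) + p). Blue gives 0.0314 M and then 0.0168 M. Their mean makes the loss constant at 50 °C 5.13 M⁻¹ h⁻¹.

**And the temperature?** In red, the same balance puts partner at 8.65 mM and later at 7.56 mM, so I treat the loss there as pseudo-first-order, and it gives 0.556 M⁻¹ h⁻¹ at 25 °C. Between those temperatures k grows by a factor of 9.23, and I carry that same logarithmic slope to the new flasks, a rough extrapolation.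

**Rank the flasks at 4.0 h.** Taking c as the excess of partner over substrate, my φ is 98.8% for gamma, 68.1% for beta and 23.3% for zeta. On the same reckoning alpha's target has a lifetime of 16.5 min, and 4.0 h is 14.5 of those, so I put alpha last.

**Does φ rank them at 12 min?** No. It multiplies what has formed, and the red run still holds 13.0% substrate after 4.00 h, so forming in red takes hours. I give no order from φ for that time.

The forecast, holding that “The rate tracks free partner”, puts gamma > beta > zeta > alpha at 4.0 h, with 80% first and 0.5% last, and beta > alpha > zeta > gamma at 12 min.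

    substrate + partner ⇌ isomer of the product (K = 390 M⁻¹, k = 18.0 M⁻¹ h⁻¹, Ea = 63.0 kJ mol⁻¹, ΔH = −37.0 kJ mol⁻¹)
    2 partner → homo dimer (k = 0.550 M⁻¹ h⁻¹, Ea = 64.0 kJ mol⁻¹)
    partner + target → over-reaction product (k = 18.0 M⁻¹ h⁻¹, Ea = 64.0 kJ mol⁻¹)
    substrate + partner ⇌ target (K = 35.0 M⁻¹, k = 910 M⁻¹ h⁻¹, Ea = 56.0 kJ mol⁻¹, ΔH = −79.0 kJ mol⁻¹)
    (constants at 70 °C)

The flasks give gamma > beta > zeta > alpha at 4.0 h, with gamma at 79.2% and alpha at 0.796%, and beta > alpha > zeta > gamma at 12 min. Alpha's substrate is 99.6% converted, and it holds 78.2% over-reaction product. Gamma, with c set to the partner left at 4.00 h, 35.4% of its charge, reckons to φ = 98.1%, and its target over target plus over-reaction product is 98.0%. Beta, with c set the same way to 52.5% of its charge, reckons to 66.8%, and the same share in beta, from 42.3% target and 19.1% over-reaction product, is 68.9%.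

(The earlier runs and the new flask are simulated from invented constants; noise was put on by code.)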